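The constants used here come from no measurement; the rest is arithmetic.

Of the 1.6 M of solid substrate charged, the solution can hold 0.82 M, about half. None of it is dissolved at the start and no coupling partner is in solution, while the gas is held at 200 mM.

solid substrate 1.6 M; gas 200 mM (held); time 2.5 h

    solid substrate ⇌ dissolved substrate, rate k1*(cs1 - [dissolved substrate]) while solid is left; crystals form when [dissolved substrate] > cs1 (cs1 = 0.82 M, k1 = 0.52 h⁻¹)
    dissolved substrate + coupling partner → target (k2 = 600 M⁻¹ h⁻¹)
    solid product ⇌ target, rate k3*(cs3 - [target]) while solid is left; crystals form when [target] > cs3 (cs3 = 0.10 M, k3 = 7.1 h⁻¹)
    coupling partner ⇌ dormant form (K4 = 9.6, k4 = 0.28 h⁻¹)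
    gas ⇌ coupling partner, rate k5*(csat - [coupling partner]) (k5 = 9.4 h⁻¹, csat = 200 mM)

- amounts and yields of target count solid product too
- given per volume of solution although it is solid: solid substrate, solid product
- at the start none of coupling partner is dissolved
- at the start none of the solid substrate is in solution
- dissolved substrate means what is dissolved; the solid is not counted in it
- run time (flask): 2.5 h

- how much target and solid product together there is at 2.5 h, in percent of the solid substrate charged
- concentration of dissolved substrate in solution at 2.5 h, in percent of saturation

The quantity I carry through this flask is the dissolution ceiling, the rate at which solid substrate enters a solution holding almost none of it, which is the dissolution coefficient times the solubility: 0.426 M h⁻¹.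

In the first instants the gas can deliver 1.88 M h⁻¹ of coupling partner into the empty solution, faster than the ceiling, and the transfer has a time constant of 0.106 h.

In the middle I freeze the partner, letting the gas replace what coupling takes. That puts it at 0.155 M. Coupling is then pseudo-first-order in dissolved substrate, at 92.8 h⁻¹, and dissolved substrate rests where coupling removes what dissolution brings: 4.60 mM, or 0.560% of saturation. Because that level lies far below the solubility, dissolution keeps running at its ceiling and is the rate-limiting step. At the ceiling I reckon that target reaches its solubility of 0.10 M after about 0.235 h; above that level crystals of solid product can form, and they count in the yield. The dormant form starts by drawing 0.0433 M h⁻¹ of partner, less than the ceiling, so I expect the partner a little below my figure.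

At the end, the charge would last 3.76 h at the ceiling, longer than the run, so solid remains at the last moment and I commit to 66.6%.

The forecast gives 65.9% and 0.56%, on the ground that “dissolution runs flat out”. Its yield stands 0.72 percentage points below mine.

This flask gives 65.9% and 0.572%, with 34% of the charge still there at the end, solid or dissolved. At the ceiling, I reckon that remainder at about another 1.28 h. For the same flask read at 1.0 h, the ceiling gives 26.6%, and the reading is 26.2%.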